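**Plan**

1. Retrosynthesis: the target is a meso 2,5-diaryl-3,4-dimethyloxolane carrying one extra O-methyl group, so the first cut is the 3-O–CH3 bond of the trimethoxyphenyl ring (back to meso bis-phenol 13), then the two 4-O–CH3 bonds and two benzyl ethers (back to 11).
2. Key cut: the oxolane C3–C4 bond (C8–C8′ in lignan numbering) and both ring C–O bonds (C7–O, C7′–O), which leads to two molecules of propenylphenol 7 plus water; 7 is cut at C7=C8 and at its benzyl ether back to 5-hydroxyvanillin.
3. Enabling feature: in the ring O1–C2–C3–C4–C5, the C3–C4 bond joins the C8 atoms of two identical aryl-C3 halves and O1 bridges the two benzylic carbons, each para to an aryl oxygen; this is the water adduct of the 8–8′ dimer of a 4-propenylphenol.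
4. Forward: benzylation and Wittig olefination give the propenylphenol; one oxidative dimerisation makes the only ring formed in the route, its three skeletal bonds and all four stereocentres; O-methylation, debenzylation, enzymatic monoacetylation, methylation and deacetylation follow.
5. Stereochemistry: the 3,4-cis methyl groups come from the erythro mode of the radical coupling, the aryl groups settle trans to their neighbouring methyls by acid equilibration through quinone methides, and the absolute configuration comes from lipase discrimination of the two enantiotopic phenols of meso 13.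

Key step: step 3

Assumption: the lipase selected by screening acetylates the phenol of the aryl ring on the (S)-configured benzylic carbon of meso 13; the sense of this discrimination cannot be predicted from the structure and decides which enantiomer is obtained.

**Route**

Step 1
Reactants: 1 5-hydroxyvanillin (3,4-dihydroxy-5-methoxybenzaldehyde); 2 benzyl bromide
Product: 4 3-(benzyloxy)-4-hydroxy-5-methoxybenzaldehyde, via disodium catecholate 3 (not isolated)
Conditions: NaH (2.2 equiv), DMSO, rt; then 2 (1.0 equiv), rt; dilute HCl work-up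
Reagents that add atoms: none
Why: In the dianion the oxygen para to the formyl group is delocalised into the aldehyde and is flanked by OMe and O−, so one equivalent of benzyl bromide should alkylate the more basic meta oxygen (Williamson ether synthesis on a catecholate dianion, a known way to 3-O-alkyl derivatives of 3,4-dihydroxybenzaldehydes).

Step 2
Reactants: 4 3-(benzyloxy)-4-hydroxy-5-methoxybenzaldehyde; 5 ethyltriphenylphosphonium bromide
Product: 7 (Z)-2-(benzyloxy)-6-methoxy-4-(prop-1-en-1-yl)phenol, via ethylidenetriphenylphosphorane 6 (not isolated)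
Conditions: 4, KN(SiMe3)2 (1.0 equiv), THF, −78 °C; then ylide from 5 (1.5 equiv) and KN(SiMe3)2 (1.5 equiv), THF, −78 °C to rt; AcOH quench
Reagents that add atoms: none
Why: Wittig olefination with a non-stabilised ylide under salt-free conditions closes the cis-oxaphosphetane under kinetic control and should give mainly the (Z)-alkene, the potassium phenoxide of 4 being a slow but competent aldehyde partner; any (E)-isomer may be carried on because it only feeds the threo dimers that are removed after step 3.

Step 3
Reactants: 7 (Z)-2-(benzyloxy)-6-methoxy-4-(prop-1-en-1-yl)phenol (two molecules)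
Product: 11 meso-4,4′-[(2R,3R,4S,5S)-3,4-dimethyloxolane-2,5-diyl]bis[2-(benzyloxy)-6-methoxyphenol], via bis-quinone methide 8 (not isolated), via hydroxy quinone methide 9 (not isolated), via oxolane 2-epimer 10 (not isolated)
Conditions: laccase (Trametes versicolor), air, acetone–aqueous NaOAc buffer (pH 5), rt; then extraction and camphorsulfonic acid (cat.), CH2Cl2, 0 °C; chromatography and crystallisation
Reagents that add atoms: water, O
Why: Laccase with O2 oxidises 7 to its phenoxyl radical, two radicals join at C8–C8′ to give bis-quinone methide 8, water adds to one quinone methide carbon (C7–O) and the resulting benzylic hydroxyl adds to the other (C7′–O) in a 5-exo-trig oxa-Michael closure that forms the oxolane. The closest known reaction type is the oxidative 8–8′ dimerisation of 4-propenyl-2,6-dialkoxyphenols by oxidases or one-electron oxidants, which gives 2,5-diaryl-3,4-dimethyloxolanes after water capture. C3 and C4 (C8, C8′) are set by the face pairing of the two radicals: (E)-4-alkenyl-2,6-dialkoxyphenols pair almost only in the threo sense (the mode by which sinapyl alcohol gives syringaresinol) and would lead to the 3,4-trans-dimethyl series, whereas the (Z)-alkene, whose twisted side chain loses that preference, is expected to couple also in the erythro sense that gives meso 8 and hence the 3,4-cis-dimethyl ring. C2 and C5 (C7, C7′) are set under thermodynamic control, because each benzylic C–O bond is para to a free phenol and ionises reversibly to a quinone methide under the acid treatment, so kinetic epimers such as 10 should drain into 11 with each aryl group trans to its neighbouring methyl. Of the selectivities needed, 8–5′ coupling is excluded because both positions ortho to the phenol carry OMe or OBn, while 8–O–4′ coupling and the threo mode are only partly suppressed, so 11 has to be separated from those products. The acid is kept weak and cold so that the benzylic cation is recaptured by oxygen and not by the electron-rich ring of the other aryl group.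

Step 4
Reactants: 11 meso-4,4′-[(2R,3R,4S,5S)-3,4-dimethyloxolane-2,5-diyl]bis[2-(benzyloxy)-6-methoxyphenol]
Product: 12 meso-(2R,3R,4S,5S)-2,5-bis[3-(benzyloxy)-4,5-dimethoxyphenyl]-3,4-dimethyloxolane
Conditions: MeI (3 equiv), K2CO3, DMF, rt
Reagents that add atoms: iodomethane, CI
Why: Williamson O-methylation of the two hindered but acidic 4-hydroxyl groups, in which no stereocentre is touched and the phenolates are methylated much faster than they could open the oxolane.

Step 5
Reactants: 12 meso-(2R,3R,4S,5S)-2,5-bis[3-(benzyloxy)-4,5-dimethoxyphenyl]-3,4-dimethyloxolane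
Product: 13 meso-5,5′-[(2R,3R,4S,5S)-3,4-dimethyloxolane-2,5-diyl]bis(2,3-dimethoxyphenol)
Conditions: H2 (1 atm), palladium on carbon (Pd/C), EtOAc–EtOH, rt
Reagents that add atoms: none
Why: Catalytic hydrogenolysis cleaves the two aryl benzyl ethers under neutral conditions at 1 atm, where the benzylic C–O bonds of the oxolane ring are expected to react much more slowly, as in the usual final debenzylation of 2,5-diaryloxolane lignans.

Step 6
Reactants: 13 meso-5,5′-[(2R,3R,4S,5S)-3,4-dimethyloxolane-2,5-diyl]bis(2,3-dimethoxyphenol)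
Product: 14 5-[(2S,3S,4R,5R)-5-(3-hydroxy-4,5-dimethoxyphenyl)-3,4-dimethyloxolan-2-yl]-2,3-dimethoxyphenyl acetate
Conditions: immobilised lipase (identity fixed by screening for the one that gives 14), vinyl acetate (3 equiv), t-BuOMe, 35 °C, stopped when 13 is consumed
Reagents that add atoms: vinyl acetate, CC(=O)OC=C
Why: Lipase-catalysed transesterification with an enol ester (enzymatic desymmetrisation of a σ-symmetric diol), in which the acetyl-enzyme should deliver its acyl group to only one of the two enantiotopic phenols, so that no new stereocentre is formed but the four existing ones acquire one absolute sense, and slower second acetylation of the minor monoacetate should raise the enantiomeric purity further.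

Step 7
Reactants: 14 5-[(2S,3S,4R,5R)-5-(3-hydroxy-4,5-dimethoxyphenyl)-3,4-dimethyloxolan-2-yl]-2,3-dimethoxyphenyl acetate
Product: 15 5-[(2S,3S,4R,5R)-3,4-dimethyl-5-(3,4,5-trimethoxyphenyl)oxolan-2-yl]-2,3-dimethoxyphenyl acetate
Conditions: MeOH (3 equiv), PPh3, DIAD, THF, 0 °C to rt
Reagents that add atoms: methanol, CO
Why: Mitsunobu etherification with methanol methylates the remaining phenol under neutral conditions, which avoids the free phenolate that could shuttle the acetyl group between molecules and erase the desymmetrisation.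

Step 8
Reactants: 15 5-[(2S,3S,4R,5R)-3,4-dimethyl-5-(3,4,5-trimethoxyphenyl)oxolan-2-yl]-2,3-dimethoxyphenyl acetate
Product: 16 5-[(2S,3S,4R,5R)-3,4-dimethyl-5-(3,4,5-trimethoxyphenyl)oxolan-2-yl]-2,3-dimethoxyphenol
Conditions: K2CO3 (cat.), MeOH, 0 °C to rt
Reagents that add atoms: none
Why: Base-catalysed methanolysis (transesterification) of the aryl acetate releases the phenol without touching the ethers or the stereocentres.

**Compound list**

1 | 5-hydroxyvanillin (3,4-dihydroxy-5-methoxybenzaldehyde) | COc1cc(C=O)cc(O)c1O | starting material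
2 | benzyl bromide | BrCc1ccccc1 | starting material
3 | disodium 5-formyl-3-methoxybenzene-1,2-diolate | COc1cc(C=O)cc([O-])c1[O-].[Na+].[Na+] | intermediate
4 | 3-(benzyloxy)-4-hydroxy-5-methoxybenzaldehyde | COc1cc(C=O)cc(OCc2ccccc2)c1O | intermediate
5 | ethyltriphenylphosphonium bromide | CC[P+](c1ccccc1)(c1ccccc1)c1ccccc1.[Br-] | starting material
6 | ethylidenetriphenylphosphorane | CC=P(c1ccccc1)(c1ccccc1)c1ccccc1 | intermediate
7 | (Z)-2-(benzyloxy)-6-methoxy-4-(prop-1-en-1-yl)phenol | C/C=C\c1cc(OC)c(O)c(OCc2ccccc2)c1 | intermediate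
8 | meso-4,4′-[(2R,3S)-2,3-dimethylbutane-1,4-diylidene]bis[2-(benzyloxy)-6-methoxycyclohexa-2,5-dien-1-one] (erythro bis-quinone methide; exocyclic alkene geometry not fixed) | C[C@H](C=C1C=C(OC)C(=O)C(OCc2ccccc2)=C1)[C@@H](C)C=C1C=C(OC)C(=O)C(OCc2ccccc2)=C1 | intermediate
9 | 2-(benzyloxy)-4-{4-[3-(benzyloxy)-4-hydroxy-5-methoxyphenyl]-4-hydroxy-2,3-dimethylbutylidene}-6-methoxycyclohexa-2,5-dien-1-one (erythro at C2/C3 of the chain, racemic, both carbinol epimers) | COc1cc(C(O)[C@@H](C)[C@@H](C)C=C2C=C(OC)C(=O)C(OCc3ccccc3)=C2)cc(OCc2ccccc2)c1O | intermediate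
10 | rac-4,4′-[(2R,3R,4S,5R)-3,4-dimethyloxolane-2,5-diyl]bis[2-(benzyloxy)-6-methoxyphenol] (one aryl cis to its neighbouring methyl; one enantiomer drawn) | COc1cc([C@@H]2O[C@@H](c3cc(OC)c(O)c(OCc4ccccc4)c3)[C@H](C)[C@@H]2C)cc(OCc2ccccc2)c1O | intermediate
11 | meso-4,4′-[(2R,3R,4S,5S)-3,4-dimethyloxolane-2,5-diyl]bis[2-(benzyloxy)-6-methoxyphenol] (methyls cis, aryls cis, each aryl trans to its neighbouring methyl) | COc1cc([C@H]2O[C@@H](c3cc(OC)c(O)c(OCc4ccccc4)c3)[C@H](C)[C@@H]2C)cc(OCc2ccccc2)c1O | intermediate
12 | meso-(2R,3R,4S,5S)-2,5-bis[3-(benzyloxy)-4,5-dimethoxyphenyl]-3,4-dimethyloxolane | COc1cc([C@H]2O[C@@H](c3cc(OC)c(OC)c(OCc4ccccc4)c3)[C@H](C)[C@@H]2C)cc(OCc2ccccc2)c1OC | intermediate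
13 | meso-5,5′-[(2R,3R,4S,5S)-3,4-dimethyloxolane-2,5-diyl]bis(2,3-dimethoxyphenol) | COc1cc([C@H]2O[C@@H](c3cc(OC)c(OC)c(O)c3)[C@H](C)[C@@H]2C)cc(O)c1OC | intermediate
14 | 5-[(2S,3S,4R,5R)-5-(3-hydroxy-4,5-dimethoxyphenyl)-3,4-dimethyloxolan-2-yl]-2,3-dimethoxyphenyl acetate | COc1cc([C@H]2O[C@@H](c3cc(OC)c(OC)c(O)c3)[C@H](C)[C@@H]2C)cc(OC(C)=O)c1OC | intermediate
15 | 5-[(2S,3S,4R,5R)-3,4-dimethyl-5-(3,4,5-trimethoxyphenyl)oxolan-2-yl]-2,3-dimethoxyphenyl acetate | COc1cc([C@H]2O[C@@H](c3cc(OC)c(OC)c(OC)c3)[C@H](C)[C@@H]2C)cc(OC(C)=O)c1OC | intermediate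
16 | 5-[(2S,3S,4R,5R)-3,4-dimethyl-5-(3,4,5-trimethoxyphenyl)oxolan-2-yl]-2,3-dimethoxyphenol | COc1cc([C@H]2O[C@@H](c3cc(OC)c(OC)c(OC)c3)[C@H](C)[C@@H]2C)cc(O)c1OC | target

**Count**

Total steps: 8. Longest linear sequence: 8 steps (1 to 16).

**Steps most likely to fail**

Step 3. The radical coupling may partition mainly into the 8–O–4′ ether and the threo 8–8′ mode, so that too little erythro dimer forms to isolate, or the acid treatment may divert the benzylic cation into ring closure onto the neighbouring arene. The fallback builds the C8–C8′ bond by enolate coupling, where the meso and racemic diastereomers are crystalline and can be interconverted by base. It sets out from 4 and returns to the route at 12.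
- Methylation of 4 (MeI, K2CO3, DMF) gives 3-(benzyloxy)-4,5-dimethoxybenzaldehyde F1.
- Addition of EtMgBr in THF gives 1-[3-(benzyloxy)-4,5-dimethoxyphenyl]propan-1-ol F2.
- Oxidation with MnO2 in CH2Cl2 gives 1-[3-(benzyloxy)-4,5-dimethoxyphenyl]propan-1-one F3.
- Oxidative coupling of its lithium enolate (LiN(i-Pr)2, THF, −78 °C, then CuCl2 in DMF) and crystallisation give meso-1,4-bis[3-(benzyloxy)-4,5-dimethoxyphenyl]-2,3-dimethylbutane-1,4-dione F4; the racemic diastereomer is recycled by base epimerisation.
- Reduction with LiAlH4 in THF gives 1,4-bis[3-(benzyloxy)-4,5-dimethoxyphenyl]-2,3-dimethylbutane-1,4-diol F5.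
- Acid-catalysed cyclodehydration (TsOH cat., CH2Cl2, 0 °C) through the benzylic cation should again place both aryl groups trans to the methyls and deliver 12.

Step 6. The enzyme may fail to tell apart two phenols that lie four bonds from the nearest stereocentre. The fallback replaces desymmetrisation by resolution. It sets out from 13 and returns at 16.
- Mono-O-methylation of 13 with one equivalent of MeI (K2CO3, acetone) gives racemic material, that is 16 together with its enantiomer 5-[(2R,3R,4S,5S)-3,4-dimethyl-5-(3,4,5-trimethoxyphenyl)oxolan-2-yl]-2,3-dimethoxyphenol F6.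
- Unchanged 13 is recycled, and the over-methylated meso-(2R,3R,4S,5S)-3,4-dimethyl-2,5-bis(3,4,5-trimethoxyphenyl)oxolane F7 is removed by chromatography.
- Preparative HPLC on a cellulose tris(3,5-dimethylphenylcarbamate) phase then separates 16 from F6.

Step 2. The phenoxide-deactivated aldehyde may olefinate sluggishly, and the long reaction time may erode the (Z) preference through equilibration of the betaine-type intermediates. The fallback removes the phenoxide from the olefination. It sets out from 4 and returns at 7.
- Silylation of 4 (TBSCl, imidazole, DMF) gives 3-(benzyloxy)-4-[(tert-butyldimethylsilyl)oxy]-5-methoxybenzaldehyde F8.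
- The now electrophilic aldehyde reacts with the salt-free ylide (5, KN(SiMe3)2, THF, −78 °C) to give (Z)-{[2-(benzyloxy)-6-methoxy-4-(prop-1-en-1-yl)phenoxy]}(tert-butyl)dimethylsilane F9.
- Desilylation with Bu4NF buffered with AcOH in THF at 0 °C gives 7.

**Further compounds**

F1 | step 3 | 3-(benzyloxy)-4,5-dimethoxybenzaldehyde | COc1cc(C=O)cc(OCc2ccccc2)c1OC
F2 | step 3 | 1-[3-(benzyloxy)-4,5-dimethoxyphenyl]propan-1-ol (racemic) | CCC(O)c1cc(OC)c(OC)c(OCc2ccccc2)c1
F3 | step 3 | 1-[3-(benzyloxy)-4,5-dimethoxyphenyl]propan-1-one | CCC(=O)c1cc(OC)c(OC)c(OCc2ccccc2)c1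
F4 | step 3 | meso-(2R,3S)-1,4-bis[3-(benzyloxy)-4,5-dimethoxyphenyl]-2,3-dimethylbutane-1,4-dione | C[C@H](C(=O)c1cc(OC)c(OC)c(OCc2ccccc2)c1)[C@@H](C)C(=O)c1cc(OC)c(OC)c(OCc2ccccc2)c1
F5 | step 3 | (2R,3S)-1,4-bis[3-(benzyloxy)-4,5-dimethoxyphenyl]-2,3-dimethylbutane-1,4-diol (carbinol epimers) | C[C@H](C(O)c1cc(OC)c(OC)c(OCc2ccccc2)c1)[C@@H](C)C(O)c1cc(OC)c(OC)c(OCc2ccccc2)c1
F6 | step 6 | 5-[(2R,3R,4S,5S)-3,4-dimethyl-5-(3,4,5-trimethoxyphenyl)oxolan-2-yl]-2,3-dimethoxyphenol (enantiomer of 16) | COc1cc([C@@H]2O[C@H](c3cc(OC)c(OC)c(OC)c3)[C@@H](C)[C@H]2C)cc(O)c1OC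
F7 | step 6 | meso-(2R,3R,4S,5S)-3,4-dimethyl-2,5-bis(3,4,5-trimethoxyphenyl)oxolane | COc1cc([C@H]2O[C@@H](c3cc(OC)c(OC)c(OC)c3)[C@H](C)[C@@H]2C)cc(OC)c1OC
F8 | step 2 | 3-(benzyloxy)-4-[(tert-butyldimethylsilyl)oxy]-5-methoxybenzaldehyde | COc1cc(C=O)cc(OCc2ccccc2)c1O[Si](C)(C)C(C)(C)C
F9 | step 2 | (Z)-{[2-(benzyloxy)-6-methoxy-4-(prop-1-en-1-yl)phenoxy]}(tert-butyl)dimethylsilane | C/C=C\c1cc(OC)c(O[Si](C)(C)C(C)(C)C)c(OCc2ccccc2)c1
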